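**Retrosynthetic overview**
1. Target 17 ⇒ keto acid 14 + (S)-glycidyl acetate 16 (carboxylic acid opens the epoxide CH2; 16 comes from (R)-glycidol).
2. 14 ⇒ alkenyl acid 13 (Wacker) ⇒ diazoketone 10 + 3-methylcyclobutanone 11: desymmetrising cyclobutanone → 2-acylcyclopentanone ring expansion (forms C11–C12, sets C13), then retro-Claisen opening (cuts C11–C15, frees the acid).
3. 10 ⇒ methyl ketone 8 (diazo transfer) ⇒ enone 5 + butenyl Grignard 6 + MeI (conjugate addition sets C5, anti methylation sets C10).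
4. 5 ⇒ 3-methylcyclohex-2-enone 1 (methyl conjugate addition and enol triflate, then acetyl by Stille coupling).
5. Ring order: the cyclohexane is bought with 1 and never broken; the only ring made is the cyclopentanone of 12 (from the cyclobutanone of 11), and it is opened again in the same flask.

Atom labels used below: ring C1–C5 and C10 (C4 = CMe2, C5 = CH carrying the oxobutyl chain C6–C8, C10 = quaternary carbon), C9 = ring-bound ketone, C11–C15 = chain to the ester carbon, C13 = methyl-bearing stereocentre.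

Assumption: the target is taken exactly as drawn, (1R,2S) in the ring (C10 methyl and C5 hydrogen cis, the two carbonyl chains cis), (3R) in the acid chain, (2R) in the glycerol unit; where the sense of induction of a chiral catalyst on a new substrate cannot be certain, the ligand antipode is the one that delivers the drawn configuration, as shown by a first run.

**Route**

Step 1
Reactants: 1 3-methylcyclohex-2-en-1-one
Product: 3 3,3-dimethylcyclohex-1-en-1-yl trifluoromethanesulfonate, via bromomagnesium enolate 2 (not isolated)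
Conditions: MeMgBr (1.2 equiv), CuBr·SMe2 (5 mol%), THF, −30 → 0 °C; then PhNTf2 (1.3 equiv), 0 °C → rt
Reagents that add atoms: methylmagnesium bromide, C[Mg]Br; N-phenylbis(trifluoromethanesulfonimide), O=S(=O)(N(c1ccccc1)S(=O)(=O)C(F)(F)F)C(F)(F)F
Why: Copper-catalysed conjugate addition of the Grignard reagent builds the gem-dimethyl carbon and leaves a regiodefined enolate (double bond towards CMe2) that is trapped on oxygen by the triflimide; no stereocentre is formed.

Step 2
Reactants: 3 3,3-dimethylcyclohex-1-en-1-yl trifluoromethanesulfonate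
Product: 5 1-(3,3-dimethylcyclohex-1-en-1-yl)ethan-1-one, via ethoxyvinyl diene 4 (not isolated)
Conditions: tributyl(1-ethoxyvinyl)stannane (1.2 equiv), Pd(PPh3)4 (5 mol%), LiCl (3 equiv), THF, 65 °C; then 1 M HCl, rt
Reagents that add atoms: tributyl(1-ethoxyvinyl)stannane, CCCC[Sn](CCCC)(CCCC)C(=C)OCC; water, O
Why: Stille coupling of the vinyl triflate (oxidative addition to zerovalent palladium, chloride-assisted transmetalation) with an acetyl-anion equivalent, then enol ether hydrolysis, gives the conjugated methyl ketone; no stereocentre is formed.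

Step 3
Reactants: 5 1-(3,3-dimethylcyclohex-1-en-1-yl)ethan-1-one; 6 but-3-en-1-ylmagnesium bromide
Product: 8 1-[(1R,2S)-2-(but-3-en-1-yl)-1,3,3-trimethylcyclohexyl]ethan-1-one, via bromomagnesium enolate 7 (not isolated)
Conditions: CuBr·SMe2 (5 mol%), 1-[2-(diphenylphosphino)ferrocenyl]ethyldicyclohexylphosphine (Josiphos, 6 mol%, in the antipode that leads to the 2S enolate 7), t-BuOMe, −78 °C, slow addition of 6 (1.3 equiv); then MeI (5 equiv), DMPU, −78 → 0 °C
Reagents that add atoms: iodomethane, CI
Why: Copper-catalysed asymmetric conjugate addition of a Grignard reagent (Feringa-type, ferrocenyl diphosphine) sets C5 under catalyst control, and the tetrasubstituted enolate 7 is then methylated anti to the new butenyl group (allylic 1,3-strain puts the chain axial, and in the other chair the axial methyl of the CMe2 group blocks the opposite trajectory), which sets C10 with methyl trans and acetyl cis to the chain.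

Step 4
Reactants: 8 1-[(1R,2S)-2-(but-3-en-1-yl)-1,3,3-trimethylcyclohexyl]ethan-1-one
Product: 10 2-diazo-1-[(1R,2S)-2-(but-3-en-1-yl)-1,3,3-trimethylcyclohexyl]ethan-1-one, via trifluoroacetyl diketone 9 (not isolated)
Conditions: LiN(SiMe3)2 (1.1 equiv), THF, −78 °C; CF3CO2CH2CF3 (1.2 equiv); then MsN3 (1.5 equiv), Et3N (1.5 equiv), H2O (1 equiv), MeCN, rt
Reagents that add atoms: methanesulfonyl azide, CS(=O)(=O)N=[N+]=[N-]; 2,2,2-trifluoroethyl trifluoroacetate, O=C(OCC(F)(F)F)C(F)(F)F (its CF3CO group is carried only by intermediate 9)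
Why: Danheiser detrifluoroacetylative diazo transfer (Regitz-type) works cleanly here because the methyl group is the only enolisable position of the ketone (C10 is quaternary); no stereocentre is touched.

Step 5
Reactants: 10 2-diazo-1-[(1R,2S)-2-(but-3-en-1-yl)-1,3,3-trimethylcyclohexyl]ethan-1-one; 11 3-methylcyclobutan-1-one
Product: 13 (3R)-6-[(1R,2S)-2-(but-3-en-1-yl)-1,3,3-trimethylcyclohexyl]-3-methyl-6-oxohexanoic acid, via acylcyclopentanone 12 (not isolated)
Conditions: 11 (2 equiv), Sc(OTf)3 (10 mol%), C2-symmetric chiral N,N′-dioxide ligand from pipecolic acid and 2,6-diisopropylaniline (12 mol%, of the handedness that delivers R at C13), CH2Cl2, −30 °C; then 2 M NaOH, THF/MeOH, 45 °C; then 1 M HCl to pH 3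
Reagents that add atoms: sodium hydroxide, [Na+].[OH-]
Why: Proposed new method: the chiral scandium triflate–N,N′-dioxide Lewis acid binds the cyclobutanone carbonyl, the diazo carbon of 10 adds to it anti to the 3-methyl group to give a β-diazonium alkoxide, and in the catalyst pocket only one of the two enantiotopic ring CH2 groups can lie anti-periplanar to the C–N2 bond, so its strain-driven 1,2-shift with loss of N2 (Tiffeneau–Demjanov-type ring expansion) forms the C11–C12 bond and fixes the remote stereocentre C13 as R; the closest known reactions are the Lewis-acid homologation of cyclobutanones with diazoacetates and the chiral-Lewis-acid desymmetrising ring expansion of 4-substituted cyclohexanones with diazo esters, neither shown for an acyl diazomethane with a 3-substituted cyclobutanone; hydroxide then opens 12 by retro-Claisen attack on the unhindered ring carbonyl (the neopentyl C9 ketone is shielded), which erases the labile C11 centre and leaves C13 untouched.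

Step 6
Reactants: 13 (3R)-6-[(1R,2S)-2-(but-3-en-1-yl)-1,3,3-trimethylcyclohexyl]-3-methyl-6-oxohexanoic acid
Product: 14 (3R)-3-methyl-6-oxo-6-[(1R,2S)-1,3,3-trimethyl-2-(3-oxobutyl)cyclohexyl]hexanoic acid
Conditions: PdCl2 (10 mol%), CuCl (20 mol%), O2 (1 atm), DMF/H2O 7:1, rt
Reagents that add atoms: water, O
Why: Tsuji–Wacker oxidation (Markovnikov oxypalladation of the terminal alkene) gives the methyl ketone; the acid and the hindered ketone are inert and no stereocentre is affected.

Step 7
Reactants: 15 (R)-glycidol [(2R)-oxiran-2-ylmethanol]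
Product: 16 (S)-glycidyl acetate [(2S)-oxiran-2-ylmethyl acetate]
Conditions: Ac2O (1.1 equiv), Et3N (1.2 equiv), DMAP (2 mol%), CH2Cl2, 0 °C
Reagents that add atoms: acetic anhydride, CC(=O)OC(C)=O
Why: Plain DMAP-catalysed O-acetylation of the primary alcohol; the epoxide stereocentre is untouched and its descriptor changes from R to S only because the CIP priorities change.

Step 8
Reactants: 14 (3R)-3-methyl-6-oxo-6-[(1R,2S)-1,3,3-trimethyl-2-(3-oxobutyl)cyclohexyl]hexanoic acid; 16 (S)-glycidyl acetate
Product: 17 (2R)-3-(acetyloxy)-2-hydroxypropyl (3R)-3-methyl-6-oxo-6-[(1R,2S)-1,3,3-trimethyl-2-(3-oxobutyl)cyclohexyl]hexanoate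
Conditions: 16 (1.5 equiv), (R,R)-N,N′-bis(3,5-di-tert-butylsalicylidene)-1,2-cyclohexanediaminocobalt (5 mol%; divalent cobalt, oxidised by air in the flask to the trivalent cobalt carboxylate), iPr2NEt (1 equiv), t-BuOMe, air, rt
Reagents that add atoms: none
Why: Cobalt–salen-catalysed addition of a carboxylic acid to a terminal epoxide (Jacobsen-type) is selective for the CH2 terminus, so the glycerol stereocentre of 16 is carried over unchanged (R in 17 by CIP priority change only), and the near-neutral conditions suppress 1,3 → 1,2 acyl migration.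

**Compound list**
1 | 3-methylcyclohex-2-en-1-one | CC1=CC(=O)CCC1 | starting material
2 | bromomagnesium 3,3-dimethylcyclohex-1-en-1-olate | CC1(C)CCCC(O[Mg]Br)=C1 | intermediate
3 | 3,3-dimethylcyclohex-1-en-1-yl trifluoromethanesulfonate | CC1(C)CCCC(OS(=O)(=O)C(F)(F)F)=C1 | intermediate
4 | 1-(1-ethoxyethenyl)-3,3-dimethylcyclohex-1-ene | CCOC(=C)C1=CC(C)(C)CCC1 | intermediate
5 | 1-(3,3-dimethylcyclohex-1-en-1-yl)ethan-1-one | CC(=O)C1=CC(C)(C)CCC1 | intermediate
6 | but-3-en-1-ylmagnesium bromide | C=CCC[Mg]Br | starting material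
7 | bromomagnesium 1-[(2S)-2-(but-3-en-1-yl)-3,3-dimethylcyclohexylidene]ethan-1-olate | C=CCC[C@H]1C(C)(C)CCCC1=C(C)O[Mg]Br | intermediate
8 | 1-[(1R,2S)-2-(but-3-en-1-yl)-1,3,3-trimethylcyclohexyl]ethan-1-one | C=CCC[C@H]1C(C)(C)CCC[C@@]1(C)C(C)=O | intermediate
9 | 1-[(1R,2S)-2-(but-3-en-1-yl)-1,3,3-trimethylcyclohexyl]-4,4,4-trifluorobutane-1,3-dione | C=CCC[C@H]1C(C)(C)CCC[C@@]1(C)C(=O)CC(=O)C(F)(F)F | intermediate
10 | 2-diazo-1-[(1R,2S)-2-(but-3-en-1-yl)-1,3,3-trimethylcyclohexyl]ethan-1-one | C=CCC[C@H]1C(C)(C)CCC[C@@]1(C)C(=O)C=[N+]=[N-] | intermediate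
11 | 3-methylcyclobutan-1-one | CC1CC(=O)C1 | starting material
12 | (4R)-2-[(1R,2S)-2-(but-3-en-1-yl)-1,3,3-trimethylcyclohexane-1-carbonyl]-4-methylcyclopentan-1-one (C2 epimers and enol forms) | C=CCC[C@H]1C(C)(C)CCC[C@@]1(C)C(=O)C1C[C@@H](C)CC1=O | intermediate
13 | (3R)-6-[(1R,2S)-2-(but-3-en-1-yl)-1,3,3-trimethylcyclohexyl]-3-methyl-6-oxohexanoic acid | C=CCC[C@H]1C(C)(C)CCC[C@@]1(C)C(=O)CC[C@@H](C)CC(=O)O | intermediate
14 | (3R)-3-methyl-6-oxo-6-[(1R,2S)-1,3,3-trimethyl-2-(3-oxobutyl)cyclohexyl]hexanoic acid | CC(=O)CC[C@H]1C(C)(C)CCC[C@@]1(C)C(=O)CC[C@@H](C)CC(=O)O | intermediate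
15 | (R)-glycidol, (2R)-oxiran-2-ylmethanol | OC[C@@H]1CO1 | starting material
16 | (S)-glycidyl acetate, (2S)-oxiran-2-ylmethyl acetate | CC(=O)OC[C@@H]1CO1 | intermediate
17 | (2R)-3-(acetyloxy)-2-hydroxypropyl (3R)-3-methyl-6-oxo-6-[(1R,2S)-1,3,3-trimethyl-2-(3-oxobutyl)cyclohexyl]hexanoate | CC(=O)CC[C@H]1C(C)(C)CCC[C@@]1(C)C(=O)CC[C@@H](C)CC(=O)OC[C@H](O)COC(C)=O | target

**Step count**
Total: 8 steps. Longest linear sequence: 7 (steps 1, 2, 3, 4, 5, 6, 8); step 7 is a one-step side branch.

**Three steps most likely to fail, with fallbacks**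

Step 5 (the proposed new step). Risks: the scandium catalyst may be held by the 1,3-diketone product 12, the acyl diazomethane may be too weak a nucleophile at −30 °C, and the methyl group may be too small a marker for a high enantiotopic-group preference. Fallback with known chemistry, setting out from 8 and coming back at 13 (it replaces steps 4 and 5 and takes C13 from the chiral pool): commercial (4S)-4-methyloxolan-2-one F1 is opened with Me3SiI and then ethanol to ethyl (3S)-4-iodo-3-methylbutanoate F2. The lithium enolate of 8 (LiN(iPr)2, THF, −78 °C; only the methyl group can enolise) is alkylated with F2 in THF/DMPU to give ethyl (3R)-6-[(1R,2S)-2-(but-3-en-1-yl)-1,3,3-trimethylcyclohexyl]-3-methyl-6-oxohexanoate F3. LiOH in aqueous THF then gives 13.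

Step 3. Risks: the diastereoselectivity rests on the substrate, but the enantioselectivity of the copper-catalysed addition to this α-substituted enone with a neopentyl β-carbon is unproven, and C-methylation of the hindered magnesium enolate may be slow. Fallback with auxiliary control, setting out from 3 and coming back at 8: palladium-catalysed carbonylation of 3 (Pd(OAc)2, 1,3-bis(diphenylphosphino)propane, CO, DMF) in the presence of the sodium salt of (2R)-bornane-10,2-sultam (or its commercial antipode, whichever gives the (1R,2S) series) gives (2R)-N-(3,3-dimethylcyclohex-1-ene-1-carbonyl)bornane-10,2-sultam F4. Oppolzer-type 1,4-addition of 6 followed by trapping of the enolate with MeI gives (2R)-N-[(1R,2S)-2-(but-3-en-1-yl)-1,3,3-trimethylcyclohexane-1-carbonyl]bornane-10,2-sultam F5. LiOH/H2O2 releases (1R,2S)-2-(but-3-en-1-yl)-1,3,3-trimethylcyclohexane-1-carboxylic acid F6, and MeLi (2.2 equiv, Et2O, 0 °C) converts F6 into 8.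

Step 8. Risks: incomplete regioselectivity of the epoxide opening and base-promoted 1,3 → 1,2 acyl migration in the 1,3-diacylglycerol during reaction or chromatography. Fallback by stepwise acylation of a protected glycerol, setting out from 14 and coming back at 17: carbodiimide/DMAP esterification of 14 with [(4S)-2,2-dimethyl-1,3-dioxolan-4-yl]methanol F7 gives [(4R)-2,2-dimethyl-1,3-dioxolan-4-yl]methyl (3R)-3-methyl-6-oxo-6-[(1R,2S)-1,3,3-trimethyl-2-(3-oxobutyl)cyclohexyl]hexanoate F8. Acetonide removal with Amberlyst 15 in methanol at rt gives (2R)-2,3-dihydroxypropyl (3R)-3-methyl-6-oxo-6-[(1R,2S)-1,3,3-trimethyl-2-(3-oxobutyl)cyclohexyl]hexanoate F9. Lipase-catalysed acetylation of the primary hydroxyl (Novozym 435, vinyl acetate, t-BuOMe, rt) then gives 17.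

**Further compounds**
F1 | step 5 | (4S)-4-methyloxolan-2-one | O=C1C[C@H](C)CO1
F2 | step 5 | ethyl (3S)-4-iodo-3-methylbutanoate | CCOC(=O)C[C@H](C)CI
F3 | step 5 | ethyl (3R)-6-[(1R,2S)-2-(but-3-en-1-yl)-1,3,3-trimethylcyclohexyl]-3-methyl-6-oxohexanoate | C=CCC[C@H]1C(C)(C)CCC[C@@]1(C)C(=O)CC[C@@H](C)CC(=O)OCC
F4 | step 3 | (2R)-N-(3,3-dimethylcyclohex-1-ene-1-carbonyl)bornane-10,2-sultam | O=S1(=O)C[C@]23CC[C@H](C[C@H]2N1C(=O)C1=CC(C)(C)CCC1)C3(C)C
F5 | step 3 | (2R)-N-[(1R,2S)-2-(but-3-en-1-yl)-1,3,3-trimethylcyclohexane-1-carbonyl]bornane-10,2-sultam | O=S1(=O)C[C@]23CC[C@H](C[C@H]2N1C(=O)[C@]1(C)CCCC(C)(C)[C@@H]1CCC=C)C3(C)C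
F6 | step 3 | (1R,2S)-2-(but-3-en-1-yl)-1,3,3-trimethylcyclohexane-1-carboxylic acid | C=CCC[C@H]1C(C)(C)CCC[C@@]1(C)C(=O)O
F7 | step 8 | [(4S)-2,2-dimethyl-1,3-dioxolan-4-yl]methanol | CC1(C)OC[C@H](CO)O1
F8 | step 8 | [(4R)-2,2-dimethyl-1,3-dioxolan-4-yl]methyl (3R)-3-methyl-6-oxo-6-[(1R,2S)-1,3,3-trimethyl-2-(3-oxobutyl)cyclohexyl]hexanoate | CC(=O)CC[C@H]1C(C)(C)CCC[C@@]1(C)C(=O)CC[C@@H](C)CC(=O)OC[C@H]1COC(C)(C)O1
F9 | step 8 | (2R)-2,3-dihydroxypropyl (3R)-3-methyl-6-oxo-6-[(1R,2S)-1,3,3-trimethyl-2-(3-oxobutyl)cyclohexyl]hexanoate | CC(=O)CC[C@H]1C(C)(C)CCC[C@@]1(C)C(=O)CC[C@@H](C)CC(=O)OC[C@H](O)CO
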